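Two questions stand, one of time and one of height, and the flask asked about is the summer run itself, followed further.

| flask | substrate | partner | protic impurity | remark | time |
|---|---|---|---|---|---|
| summer | 0.050 M | 0.060 M | 1 mM | the very flask that is asked about, followed so far |  |
| noon | 0.050 M | 0.12 M | 1 mM | run made earlier |  |
| flask | 0.050 M | 0.0600 M | 1.00 mM |  | 5.0 d |

* the best time, 5.0 d at the latest, for target
* the amount of target, in percent of the substrate charged, at that time

- summer (time / h: target / %): 3.00: 20.7; 5.00: 33.4; 8.00: 43.2; 12.0: 46.8; 20.0: 40.9; 30.0: 27.8; 50.0: 9.9
- noon (time / d: target / %): 0.125: 24.2; 0.208: 35.5; 0.417: 47.1; 0.625: 46.9; 1.25: 28.5; 2.08: 9.6; 4.00: 1.3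

(readings scatter by 0.5 percentage points)

Read the summer table downward. Target reads highest, 46.8% of the substrate charged, at 12.0 h. It then falls from 27.8% at 30.0 h to 9.9% at 50.0 h, a factor e every 0.807 d. Call that the loss lifetime: the time in which the tail of target shrinks by a factor e.

Now read the noon table, with twice the partner. Its tail gives 0.763 d, close to the summer value, so you may read the tails of these two runs as first-order.

Next, set the zero of the scale. If target were made with the same first-order constant as it is lost, its peak would stand at one lifetime and hold 36.8% of the charge. The highest summer reading stands earlier, at 0.620 lifetimes, and higher, so the summer rise reads quicker than the tail. My own reckoning puts the maximum near that early reading, with the limit at 6.20 lifetimes.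

The forecast says 0.51 d (0.45 d to 0.58 d) and 47.1% (46.4% to 47.9%), noting that “Neither run shows any sign of a late recovery”.

The flask gives 46.8% at 0.521 d, inside both ranges.

    substrate ⇌ open intermediate (K = 1.50, k = 0.110 h⁻¹)
    partner + protic impurity → quenched reagent (k = 510 M⁻¹ h⁻¹)
    open intermediate + second intermediate → target (k = 91.0 M⁻¹ h⁻¹)
    target → over-reaction product (k = 0.0620 h⁻¹)
    partner → second intermediate (k = 0.260 h⁻¹)
    open intermediate → decomposed reagent (k = 0.00570 h⁻¹)

In the asked flask at 0.521 d, substrate still stands at 26.6% of its charge. Carried from that peak, the loss lifetime gives 0.182% of target at 5.0 d, and the asked flask holds 0.151%. In the noon run, it carries the 9.6% read at 2.08 d to 0.889% at 4.00 d, where the reading is 1.3%.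

The runs are simulated for an exercise.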